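Side loss per target is the ratio I want: starting material lost to anything but target, divided by target formed. Even odds, a ratio of 1, is the zero of my scale; above it the side steps are ahead of target.

| setting | birch | elm | larch | ochre | grey |
|---|---|---|---|---|---|
| starting material | 0.044 M | 0.066 M | 0.10 M | 0.060 M | 0.10 M |
| reagent | 0.15 M | 0.15 M | 0.15 M | 0.150 M | 0.150 M |
| second substrate | 0.50 M | 0.50 M | 0.52 M | 1.00 M | 0.500 M |
| protic impurity | 0.10 M | 0.10 M | 0.10 M | 0.300 M | 0.100 M |
| temperature | 45 °C | 56 °C | 45 °C | 50 °C | 50 °C |
| remark | run made earlier | run made earlier | run made earlier |  |  |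
| time |  |  |  | 5.0 min | 5.0 min |

| run | time / min | target / % | starting material / % |
|---|---|---|---|
| birch | 0.667 | 7 | 87 |
| birch | 2.00 | 14 | 70 |
| birch | 3.00 | 18 | 60 |
| birch | 5.00 | 26 | 48 |
| elm | 0.667 | 11 | 74 |
| elm | 2.00 | 25 | 48 |
| elm | 3.00 | 33 | 37 |
| elm | 5.00 | 36 | 29 |
| larch | 0.417 | 6 | 89 |
| larch | 1.00 | 8 | 81 |
| larch | 2.00 | 15 | 60 |
| larch | 5.00 | 21 | 36 |

(readings scatter by 2 percentage points)

- the winner by amount of target, in percent of the starting material charged; "neither" if no more than 2 percentage points parts them (ochre / grey / neither)
- how much target is there at the end, in percent of the starting material charged: ochre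
- how much target is there at the end, in percent of the starting material charged: grey

I read the last row of each run. Birch stands at 1.00, on the zero. Larch, at the same 45 °C, gives 2.05, so in these readings the ratio climbs with c(starting material), as expected if homo dimer competes with target. A line through these two has slope 18.7 M⁻¹ and intercept 0.177; I take that intercept for the quench, though it is a small difference of scattered readings. Elm, at 56 °C, gives 0.972, against 1.41 on the line at its charge, so in these readings warming lowers the ratio. Since 50 °C lies near the middle, I use the square root of that quotient, 0.830.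

Grey then has a side loss per target of 1.70. Ochre, with the intercept scaled by c(protic impurity) and the slope taken at its lower c(starting material), has 1.37, and that scaling is a guess. With conversion near 67.5%, the mean of larch and elm, target is conversion over one plus the ratio: 25.0% for grey, 28.5% for ochre. My reckoning puts ochre ahead by 3.5 percentage points, but each reading scatters by 2 points and the ochre figure rests on the guessed scaling, so I commit to neither.

The forecast says grey, with 16% for ochre and 23% for grey, where I say neither: “Ochre has doubled reagent loss and triple the quench”.

Ochre gives 27.3% and grey 26.7%, so the winner is neither.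

    starting material + reagent → target (k = 0.0170 M⁻¹ s⁻¹, Ea = 74.0 kJ mol⁻¹)
    second substrate + reagent → second product (k = 8.20 × 10⁻⁴ M⁻¹ s⁻¹, Ea = 56.0 kJ mol⁻¹)
    2 starting material → homo dimer (k = 0.0200 M⁻¹ s⁻¹, Ea = 49.0 kJ mol⁻¹)
    reagent ⇌ dormant form (K = 2.00, k = 0.00250 s⁻¹, Ea = 95.0 kJ mol⁻¹, ΔH = −17.0 kJ mol⁻¹)
    starting material + protic impurity → quenched substrate (k = 0.00440 M⁻¹ s⁻¹, Ea = 57.0 kJ mol⁻¹)
    (constants at 50 °C)

Ochre holds 23.0% homo dimer and 20.6% quenched substrate, grey 37.0% and 6.67%, and side loss per target comes to 1.60 in ochre and 1.64 in grey, against my 1.70 for grey. Reagent stands in neither side equation, and for the neighbour of grey charged with 0.060 M reagent I stretch 1.70 by 2.50 to 4.25. Its conversion of 63.6% then gives 12.1%, and that neighbour holds 11.6% target.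

(All runs were computed on assumed constants; noise was put on by code.)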